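The south run ends at 42 % Q and the north-west run at 19 %, both read at 30.0 h with a scatter of 1.5 percentage points. Both take the same L charge over the same 30 h, and they differ in the E charged. Yet both read 0 % at 5.00 h, though E differs by a factor of 4.00, so I see no early time that moves with E, and I turn to amounts.

| setting | south | north-west | flask |
|---|---|---|---|
| E | 0.10 M | 0.40 M | 0.20 M |
| L | 0.22 M (fed, over 30 h) | 0.22 M (fed, over 30 h) | 0.220 M (fed, over 30 h) |
| remark | run made earlier; the fed solution adds 0.20 times the starting volume | run made earlier; the fed solution adds 0.20 times the starting volume | the fed solution adds 0.20 times the starting volume |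
| time |  |  | 30 h |

- south (time / h: Q / %): 2.50: 0; 5.00: 0; 8.00: 3; 15.0: 15; 30.0: 42
- north-west (time / h: Q / %): 2.50: 1; 5.00: 0; 8.00: 1; 15.0: 8; 30.0: 19

(standard deviation of a reading: 1.5 percentage points)

- every charge counts on the volume at the start, and the solution that is fed holds the whole dose
- on the list of suspects stand: X <-> Q; L -> J; X <-> D; E + L -> X + Z

My two amounts are the L charged and the E charged. The dose ratio, L charged over E charged, is 1.10 in the new flask. South has 2.20, so if one L takes one E, E is the limiting reagent there. North-west has 0.550, so L is the limiting reagent there. The new flask's ratio is the geometric mean of these two, halfway on a log scale, so I take the mean of the end readings: 30.5 % Q at 30 h. Early on, I expect Q near the 0 % and 1 % the runs read at 2.50 h.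

- amount of Q in percent of the E charged, at 3.0 h, 10 h, 20 h and 30 h

The forecast, reasoning that “Quadrupling E therefore roughly doubles Q”, gives 0.2 %, 4.5 %, 17 % and 29 %, and at the last time my reckoning stands above it.

The flask gives 0.269 %, 4.66 %, 17.4 % and 32.5 %, so its end lies 2 points above my 30.5 %.

    X ⇌ Q (K = 9.90, k = 0.0540 /h)
    L → J (k = 0.0470 /h)
    X ⇌ D (K = 5.00, k = 0.0180 /h)
    E + L → X + Z (k = 2.30 /M/h)

At 30.0 h this flask still holds 31.1 % of its E charged as X. Now take this flask with half the L: its dose ratio is 0.550, the north-west value, where Q read 19 %, so I expect about that again. That half-L flask gives 17.8 %.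

(The data were computed with made-up constants; the scatter is artificial.)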